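The target is what I want from these flasks, but it is the kinetic product: it slides on to its isomer, which the thermodynamic balance favours by a factor 21 at 35 °C. Starting material joins the coupling partner to give the intermediate, the intermediate gives up the released group and becomes target, the released group leaves as by-product, and two starting material can also meet as homo dimer.

all flasks: starting material 20 mM; coupling partner 80.0 mM; time 1.0 h
- zeta: temperature 35 °C
- alpha: at 35 °C until 40 min, from then on at 20 °C
- eta: temperature 20 °C

    starting material + coupling partner ⇌ intermediate (K1 = 34 L mol⁻¹, k1 = 0.0113 L mol⁻¹ s⁻¹, Ea1 = 72.0 kJ mol⁻¹, ΔH1 = −17.0 kJ mol⁻¹)
    intermediate ⇌ target + released group (K2 = 0.00897 M, k2 = 8.82 × 10⁻⁴ s⁻¹, Ea2 = 87.0 kJ mol⁻¹, ΔH2 = −2.00 kJ mol⁻¹)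
    released group → by-product carried off (k3 = 0.00309 s⁻¹, Ea3 = 91.0 kJ mol⁻¹)
    target ⇌ isomer of the product (K4 = 21, k4 = 7.60 × 10⁻⁴ s⁻¹, Ea4 = 98.0 kJ mol⁻¹, ΔH4 = 4.00 kJ mol⁻¹)
    2 starting material → homo dimer (k5 = 0.0170 L mol⁻¹ s⁻¹, Ea5 = 70.0 kJ mol⁻¹)
    (constants at 35 °C)

* the flask that comes out highest in amount of target, in percent of the starting material charged, or "all alike" when all lie within 1.5 percentage points (zeta / alpha / eta / all alike)
* target at the end, in percent of the starting material charged, zeta
* target at the end, in percent of the starting material charged, alpha
* target at the end, in percent of the starting material charged, eta

- in percentages every species weighs as the starting material in it: one homo dimer counts as two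
- a doubled species enters its step squared and goes two at a time
- constants are those at 35 °C; use the activation energies and enthalpies for any other temperature

Zeta and alpha look nearly the same: they have the same charge and the same bath up to 40 min, so they hold the same at that moment. They part over the last 20.0 min, and since the question is what stands at the end, I work with the fraction left and not with the fraction made. The forward slide to the isomer runs at k[target], so with nothing else acting, a fixed fraction of the target standing at the start of a stretch at one temperature survives, exp(−k·t), whatever the amount. Over the last stretch the forward slide by itself leaves 40.2 % in zeta. In alpha, whose constant falls to 1.07 × 10⁻⁴ s⁻¹, it leaves 87.9 %. This fraction, [target] at the end of a stretch over [target] at its start with the forward slide acting by itself, is what I carry: the keep, in the usual term the first-order survival.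

So alpha's keep is twice zeta's. The keep counts no making, and the intermediate goes on feeding target in both flasks. But cooling slows the constant of the slide by a factor 7.08 and that of the forward release of target from the intermediate by 5.7, so the constant of the loss falls further than that of the feed, and I expect alpha above zeta. My reckoning stops at these fractions and puts no amount on the target.

The forecast names alpha as highest, with 15.5 % in zeta, 18.2 % in alpha and 8.5 % in eta, on the ground that “cooling at that point nearly freezes the loss”. Beside that phrase, my keep for alpha still lets 12.1 % of the target standing at the change go by the forward slide.

The simulation gives 15.8 % in zeta, 18.9 % in alpha and 9.51 % in eta, so alpha stands highest. The forecast's widest gap is 1 percentage point, in eta.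

In alpha, the 18.6 % of target at 0.667 h times the keep is 16.3 %, so the end figure stands 2.6 points above the keep, the net of everything but the forward slide. In eta, cold from the start, the forward half-life of target to isomer at the end is 1.8 h, longer than the hour, and target is made 4.24 times faster than it is used up, each step taken net, with 36.5 % starting material still there. A flask like eta kept at 5 °C has a keep of 95.7 % over the whole 1.0 h. That neighbour ends with 0.549 % target, 0.00840 % isomer and 76.8 % starting material.

(Its constants stand for no real mixture; the flask was simulated.)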